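A direct plan would build the central diaryl ether first and both pyranone rings last.
The protected phenol A1 would be O-arylated, its formyl group degraded to a phenol, and the ring iodinated, O-aroylated and acetylated by Stille coupling to give keto acid A2.
Esterification with acetophenone A3 would give bis-ester A4; a twofold Baker–Venkataraman shift and cyclodehydration would give tetrabenzyl biflavone A5, and hydrogenolysis the target.
Weak point 1, the linear run-up to A2: allyl on/off, CHO to OH, iodination and a Stille acetylation of a di-ortho-substituted iodide only adjust protecting groups and oxidation level around one acetophenone ring.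
Weak point 2, the twofold O-to-C aroyl shift on A4: two aryl esters and two enolates sit in one molecule under excess LiHMDS, so cross- and intermolecular transacylation must be held back by high dilution exactly where all material converges.
Weak point 3, the last-step hydrogenolysis of four benzyl ethers beside two chromone C2=C3 bonds on a poorly soluble biflavone: over-reduction to flavanones would be paid for at the very end.

**Retrosynthetic overview**
Each chromone would be cut at C4a–C4, C8a–O1 and O1–C2, back to an aryne and an arylpropiolic acid, so no acetophenone, aryl ester or diketone is ever needed.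
The hexasubstituted ring A'' (C4a''–C, C5''–O, C6''–OAr, C7''–O, C8a''–O) would come from a 3,5-bis(benzyloxy)-4-aryloxybenzyne; the benzyloxy group beside the triple bond sends the carboxylate oxygen to C8a'' and the acyl group to C4a''.
Ring order: the C6''–O–C4' diaryl ether is made on the aryne precursor (step 4), pyranone ring C'' closes in step 6, and pyranone ring C closes in step 10 by the same cascade with 3,5-dimethoxybenzyne.
The iodide carried through step 6 becomes the second propiolic acid in one step; one BCl3 treatment removes three benzyl groups and the chelated 5-O-methyl group, so no hydrogenation meets the C2=C3 bonds.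

Key step: step 6

Remark: 3,5-bis(benzyloxy)phenol is taken as a catalogue compound, like the other starting materials.

Step 1
Reactants: 1 3,5-bis(benzyloxy)phenol
Product: 2 2-bromo-3,5-bis(benzyloxy)phenol
Conditions: NBS (1.0 equiv), CH2Cl2, −78 °C to rt
Reagents that add atoms: N-bromosuccinimide, O=C1CCC(=O)N1Br
Why: Electrophilic aromatic bromination; in a non-polar solvent at low temperature bromine should enter ortho to the free phenol, the two ortho sites being equivalent and C4 being shielded between two benzyloxy groups.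

Step 2
Reactants: 2 2-bromo-3,5-bis(benzyloxy)phenol
Product: 4 3,5-bis(benzyloxy)-2-bromobenzene-1,4-diol, via p-quinone 3 (not isolated)
Conditions: ON(SO3K)2 (Fremy's salt, 2.5 equiv), KH2PO4, acetone–H2O, 0 °C to rt; then Na2S2O4, EtOAc–H2O
Reagents that add atoms: potassium nitrosodisulfonate, [O]N(S(=O)(=O)[O-])S(=O)(=O)[O-].[K+].[K+]
Why: Teuber oxidation: the phenoxyl radical should be trapped by a second nitrosodisulfonate radical at the free para carbon, loss of imidodisulfonate gives the p-quinone, and dithionite reduces it to the hydroquinone; this installs the oxygen that becomes the diaryl ether oxygen on C6''.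

Step 3
Reactants: 4 3,5-bis(benzyloxy)-2-bromobenzene-1,4-diol
Product: 7 3,5-bis(benzyloxy)-4-hydroxy-2-(trimethylsilyl)phenyl trifluoromethanesulfonate, via bis-silyl ether 5 (not isolated), via silyl-ether triflate 6 (not isolated)
Conditions: HMDS (1.5 equiv), THF, 70 °C, then evaporation; n-BuLi (1.1 equiv), THF, −78 °C; Tf2O (1.2 equiv), −78 °C; then aq. citric acid, THF, 0 °C
Reagents that add atoms: hexamethyldisilazane, C[Si](C)(C)N[Si](C)(C)C; trifluoromethanesulfonic anhydride, O=S(=O)(OS(=O)(=O)C(F)(F)F)C(F)(F)F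
Why: After O-silylation of both hydroxyls, bromine–lithium exchange gives an aryllithium that takes the silyl group only from the neighbouring oxygen (1,3-retro-Brook rearrangement), the lithium phenoxide so freed is triflated, and the untouched hindered O–SiMe3 group is hydrolysed on work-up to leave the phenol between the two benzyloxy groups.

Step 4
Reactants: 7 3,5-bis(benzyloxy)-4-hydroxy-2-(trimethylsilyl)phenyl trifluoromethanesulfonate; 8 (4-iodophenyl)boronic acid
Product: 9 3,5-bis(benzyloxy)-4-(4-iodophenoxy)-2-(trimethylsilyl)phenyl trifluoromethanesulfonate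
Conditions: Cu(OAc)2 (1.5 equiv), pyridine (5 equiv), 4 Å MS, CH2Cl2, air, rt
Reagents that add atoms: none
Why: Chan–Lam–Evans oxidative C–O coupling, which runs at room temperature without fluoride or strong base, so the silyl triflate should stay intact and the aryl iodide should not react with copper.

Step 5
Reactants: 10 1-(benzyloxy)-4-iodobenzene; 11 propiolic acid (prop-2-ynoic acid)
Product: 12 3-[4-(benzyloxy)phenyl]prop-2-ynoic acid
Conditions: Pd(PPh3)2Cl2 (2.5 mol%), 1,4-bis(diphenylphosphino)butane (5 mol%), DBU (2.2 equiv), DMSO, 30 °C; then 1 M HCl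
Reagents that add atoms: none
Why: Copper-free Sonogashira-type coupling of an aryl iodide with propiolic acid, run near room temperature so that the arylpropiolic acid should not decarboxylate.

Step 6
Reactants: 9 3,5-bis(benzyloxy)-4-(4-iodophenoxy)-2-(trimethylsilyl)phenyl trifluoromethanesulfonate; 12 3-[4-(benzyloxy)phenyl]prop-2-ynoic acid
Product: 15 5,7-bis(benzyloxy)-2-[4-(benzyloxy)phenyl]-6-(4-iodophenoxy)-4H-chromen-4-one, via aryne 13 (not isolated), via o-hydroxyaryl ynone 14 (not isolated)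
Conditions: 12 (1.2 equiv), CsF (4 equiv), THF, 125 °C, sealed tube
Reagents that add atoms: none
Why: Fluoride strips the silyl group of 9 and triflate leaves to give aryne 13; the carboxylate oxygen of 12 adds to the aryne carbon remote from the flanking benzyloxy group (the future C8a''), and the aryl anion formed at C4a'', stabilised inductively by the adjacent C5''–O bond, attacks the ester carbonyl through a four-membered transition state, so that a 1,3 O-to-C acyl shift delivers the o-acylphenoxide of ynone 14. The phenoxide then closes ring C'' by 6-endo-dig oxa-Michael addition to the ynone β-carbon (O1''–C2''), preferred over 5-exo-dig attack because the carbonyl polarises the alkyne toward that carbon, and protonation at C3'' ends the cascade. The closest known reaction is the fluoride-induced C–O insertion of arynes into carboxylic acids to give o-hydroxyaryl ketones, which with arylpropiolic acids runs on to flavones. Three bonds (C8a''–O1'', C4a''–C4'', O1''–C2'') and the full substitution pattern of ring A'' are set in one operation, and no stereocentre is created. The step needs regiocontrol on an unsymmetrical aryne and an acyl shift faster than protonation of the aryl anion: the first should be secured by the C5'' benzyloxy group beside the triple bond and the unhindered C8a'' terminus, the second by THF at high temperature with no proton source other than the acid itself. The aryl iodide, the benzyl ethers and the diaryl ether are inert to CsF and to the aryne.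

Step 7
Reactants: 15 5,7-bis(benzyloxy)-2-[4-(benzyloxy)phenyl]-6-(4-iodophenoxy)-4H-chromen-4-one; 11 propiolic acid
Product: 16 3-[4-({5,7-bis(benzyloxy)-2-[4-(benzyloxy)phenyl]-4-oxo-4H-chromen-6-yl}oxy)phenyl]prop-2-ynoic acid
Conditions: Pd(PPh3)2Cl2 (5 mol%), 1,4-bis(diphenylphosphino)butane (10 mol%), DBU (2.2 equiv), DMSO, 30 °C; then 1 M HCl
Reagents that add atoms: none
Why: The same copper-free Sonogashira-type coupling with propiolic acid; the chromone and the benzyl ethers should tolerate DBU in DMSO at this temperature.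

Step 8
Reactants: 17 3,5-dimethoxyphenol
Product: 18 2-bromo-3,5-dimethoxyphenol
Conditions: NBS (1.0 equiv), CH2Cl2, −78 °C to rt
Reagents that add atoms: N-bromosuccinimide, O=C1CCC(=O)N1Br
Why: Ortho-selective electrophilic bromination of the phenol, as in step 1.

Step 9
Reactants: 18 2-bromo-3,5-dimethoxyphenol
Product: 20 3,5-dimethoxy-2-(trimethylsilyl)phenyl trifluoromethanesulfonate, via silyl ether 19 (not isolated)
Conditions: HMDS (1.0 equiv), THF, 70 °C, then evaporation; n-BuLi (1.1 equiv), THF, −78 °C; Tf2O (1.2 equiv), −78 °C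
Reagents that add atoms: hexamethyldisilazane, C[Si](C)(C)N[Si](C)(C)C; trifluoromethanesulfonic anhydride, O=S(=O)(OS(=O)(=O)C(F)(F)F)C(F)(F)F
Why: O-silylation, bromine–lithium exchange, 1,3-retro-Brook rearrangement and triflation of the resulting phenoxide, the standard entry to o-silylaryl triflates.

Step 10
Reactants: 16 3-[4-({5,7-bis(benzyloxy)-2-[4-(benzyloxy)phenyl]-4-oxo-4H-chromen-6-yl}oxy)phenyl]prop-2-ynoic acid; 20 3,5-dimethoxy-2-(trimethylsilyl)phenyl trifluoromethanesulfonate
Product: 23 5,7-bis(benzyloxy)-2-[4-(benzyloxy)phenyl]-6-[4-(5,7-dimethoxy-4-oxo-4H-chromen-2-yl)phenoxy]-4H-chromen-4-one, via 3,5-dimethoxybenzyne 21 (not isolated), via o-hydroxyaryl ynone 22 (not isolated)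
Conditions: 20 (2.0 equiv), CsF (5 equiv), THF, 125 °C, sealed tube
Reagents that add atoms: none
Why: The same aryne C–O insertion, acyl shift and 6-endo-dig oxa-Michael cascade as in step 6; the carboxylate should add to the aryne carbon remote from the 3-methoxy group, which places the carbonyl beside that methoxy group and gives the 5,7-dimethoxy pattern of ring A.

Step 11
Reactants: 23 5,7-bis(benzyloxy)-2-[4-(benzyloxy)phenyl]-6-[4-(5,7-dimethoxy-4-oxo-4H-chromen-2-yl)phenoxy]-4H-chromen-4-one
Product: 24 neocryptomerin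
Conditions: BCl3 (12 equiv), pentamethylbenzene (9 equiv), CH2Cl2, −78 °C to rt; then H2O, 0 °C
Reagents that add atoms: none
Why: Lewis-acid ether cleavage: the three benzyl ethers should be cleaved at low temperature with pentamethylbenzene trapping the benzyl cations, and on warming the 5-O-methyl group peri to the C4 carbonyl should be removed through a six-membered boron chelate, while the non-chelated 7-O-methyl group, the diaryl ether and both C2=C3 bonds should survive.

**Compound list**

1 | 3,5-bis(benzyloxy)phenol | Oc1cc(OCc2ccccc2)cc(OCc2ccccc2)c1 | starting material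
2 | 2-bromo-3,5-bis(benzyloxy)phenol | Oc1cc(OCc2ccccc2)cc(OCc2ccccc2)c1Br | intermediate
3 | 3,5-bis(benzyloxy)-2-bromocyclohexa-2,5-diene-1,4-dione (p-quinone, not isolated) | O=C1C=C(OCc2ccccc2)C(=O)C(OCc2ccccc2)=C1Br | intermediate
4 | 3,5-bis(benzyloxy)-2-bromobenzene-1,4-diol | Oc1cc(OCc2ccccc2)c(O)c(OCc2ccccc2)c1Br | intermediate
5 | [3,5-bis(benzyloxy)-2-bromo-1,4-phenylene]bis(oxy)bis(trimethylsilane) (not isolated) | C[Si](C)(C)Oc1cc(OCc2ccccc2)c(O[Si](C)(C)C)c(OCc2ccccc2)c1Br | intermediate
6 | 3,5-bis(benzyloxy)-2-(trimethylsilyl)-4-[(trimethylsilyl)oxy]phenyl trifluoromethanesulfonate (not isolated) | C[Si](C)(C)Oc1c(OCc2ccccc2)cc(OS(=O)(=O)C(F)(F)F)c([Si](C)(C)C)c1OCc1ccccc1 | intermediate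
7 | 3,5-bis(benzyloxy)-4-hydroxy-2-(trimethylsilyl)phenyl trifluoromethanesulfonate | Oc1c(OCc2ccccc2)cc(OS(=O)(=O)C(F)(F)F)c([Si](C)(C)C)c1OCc1ccccc1 | intermediate
8 | (4-iodophenyl)boronic acid | OB(O)c1ccc(I)cc1 | starting material
9 | 3,5-bis(benzyloxy)-4-(4-iodophenoxy)-2-(trimethylsilyl)phenyl trifluoromethanesulfonate | C[Si](C)(C)c1c(OS(=O)(=O)C(F)(F)F)cc(OCc2ccccc2)c(Oc2ccc(I)cc2)c1OCc1ccccc1 | intermediate
10 | 1-(benzyloxy)-4-iodobenzene | Ic1ccc(OCc2ccccc2)cc1 | starting material
11 | propiolic acid | C#CC(=O)O | starting material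
12 | 3-[4-(benzyloxy)phenyl]prop-2-ynoic acid | OC(=O)C#Cc1ccc(OCc2ccccc2)cc1 | intermediate
13 | 3,5-bis(benzyloxy)-4-(4-iodophenoxy)benzyne (not isolated) | Ic1ccc(OC2=C(OCc3ccccc3)C#CC=C2OCc2ccccc2)cc1 | intermediate
14 | 1-[2,4-bis(benzyloxy)-6-hydroxy-3-(4-iodophenoxy)phenyl]-3-[4-(benzyloxy)phenyl]prop-2-yn-1-one (not isolated) | O=C(C#Cc1ccc(OCc2ccccc2)cc1)c1c(O)cc(OCc2ccccc2)c(Oc2ccc(I)cc2)c1OCc1ccccc1 | intermediate
15 | 5,7-bis(benzyloxy)-2-[4-(benzyloxy)phenyl]-6-(4-iodophenoxy)-4H-chromen-4-one | O=c1cc(-c2ccc(OCc3ccccc3)cc2)oc2cc(OCc3ccccc3)c(Oc3ccc(I)cc3)c(OCc3ccccc3)c12 | intermediate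
16 | 3-[4-({5,7-bis(benzyloxy)-2-[4-(benzyloxy)phenyl]-4-oxo-4H-chromen-6-yl}oxy)phenyl]prop-2-ynoic acid | OC(=O)C#Cc1ccc(Oc2c(OCc3ccccc3)cc3oc(-c4ccc(OCc5ccccc5)cc4)cc(=O)c3c2OCc2ccccc2)cc1 | intermediate
17 | 3,5-dimethoxyphenol | COc1cc(O)cc(OC)c1 | starting material
18 | 2-bromo-3,5-dimethoxyphenol | COc1cc(O)c(Br)c(OC)c1 | intermediate
19 | (2-bromo-3,5-dimethoxyphenoxy)trimethylsilane (not isolated) | COc1cc(O[Si](C)(C)C)c(Br)c(OC)c1 | intermediate
20 | 3,5-dimethoxy-2-(trimethylsilyl)phenyl trifluoromethanesulfonate | COc1cc(OC)c([Si](C)(C)C)c(OS(=O)(=O)C(F)(F)F)c1 | intermediate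
21 | 3,5-dimethoxybenzyne (not isolated) | COC1=CC(OC)=CC#C1 | intermediate
22 | 3-[4-({5,7-bis(benzyloxy)-2-[4-(benzyloxy)phenyl]-4-oxo-4H-chromen-6-yl}oxy)phenyl]-1-(2-hydroxy-4,6-dimethoxyphenyl)prop-2-yn-1-one (not isolated) | COc1cc(O)c(C(=O)C#Cc2ccc(Oc3c(OCc4ccccc4)cc4oc(-c5ccc(OCc6ccccc6)cc5)cc(=O)c4c3OCc3ccccc3)cc2)c(OC)c1 | intermediate
23 | 5,7-bis(benzyloxy)-2-[4-(benzyloxy)phenyl]-6-[4-(5,7-dimethoxy-4-oxo-4H-chromen-2-yl)phenoxy]-4H-chromen-4-one | COc1cc(OC)c2c(=O)cc(-c3ccc(Oc4c(OCc5ccccc5)cc5oc(-c6ccc(OCc7ccccc7)cc6)cc(=O)c5c4OCc4ccccc4)cc3)oc2c1 | intermediate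
24 | neocryptomerin, 5,7-dihydroxy-6-[4-(5-hydroxy-7-methoxy-4-oxo-4H-chromen-2-yl)phenoxy]-2-(4-hydroxyphenyl)-4H-chromen-4-one | COc1cc(O)c2c(=O)cc(-c3ccc(Oc4c(O)cc5oc(-c6ccc(O)cc6)cc(=O)c5c4O)cc3)oc2c1 | target

**Step count**
Total: 11 steps. Longest linear sequence: 8 steps (steps 1, 2, 3, 4, 6, 7, 10, 11).

**Steps most likely to fail**

Step 6. The aryl anion may be protonated before the acyl shift, which would end at an aryl ester, or the propiolic acid may decarboxylate at 125 °C before it is captured. The fallback sets out from 9 and returns at 15; it separates C-acylation from ring closure. Compound 9 would be treated with acetic acid and CsF in THF at 125 °C, the parent case of the aryne C–O insertion, to give 1-[2,4-bis(benzyloxy)-6-hydroxy-3-(4-iodophenoxy)phenyl]ethanone F1. O-Aroylation with 4-(benzyloxy)benzoyl chloride in pyridine would give 2-acetyl-3,5-bis(benzyloxy)-4-(4-iodophenoxy)phenyl 4-(benzyloxy)benzoate F2. KOH in pyridine at 50 °C (Baker–Venkataraman rearrangement) would give 1-[2,4-bis(benzyloxy)-6-hydroxy-3-(4-iodophenoxy)phenyl]-3-[4-(benzyloxy)phenyl]propane-1,3-dione F3, and p-TsOH in toluene at 80 °C would close ring C'' to 15.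

Step 10. The same competition between acyl shift and protonation, or decarboxylation of the advanced acid 16, would now cost late-stage material. The fallback sets out from 15, bypasses 16 and 20, and returns at 23 by chalcone chemistry. Reductive carbonylation of the iodide (Pd(OAc)2, di(1-adamantyl)-n-butylphosphine, CO/H2 1:1 at 5 bar, TMEDA, toluene, 100 °C) would give 4-({5,7-bis(benzyloxy)-2-[4-(benzyloxy)phenyl]-4-oxo-4H-chromen-6-yl}oxy)benzaldehyde F4. Claisen–Schmidt condensation with commercial 1-(2-hydroxy-4,6-dimethoxyphenyl)ethanone (KOH, EtOH–THF, rt) would give (2E)-3-[4-({5,7-bis(benzyloxy)-2-[4-(benzyloxy)phenyl]-4-oxo-4H-chromen-6-yl}oxy)phenyl]-1-(2-hydroxy-4,6-dimethoxyphenyl)prop-2-en-1-one F5. Oxidative cyclisation with catalytic I2 in DMSO at 120 °C would then give 23.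

Step 4. Copper-mediated C–O bond formation at a phenoxide flanked by two benzyloxy groups may be slow, so that protodeboronation and homocoupling of the boronic acid consume the partner. The fallback sets out from 7 and returns at 16; it replaces copper by ligand coupling on trivalent iodine. Compound 7 would be arylated with commercial bis(4-bromophenyl)iodonium trifluoromethanesulfonate (K2CO3, MeCN, 40 °C) to give 3,5-bis(benzyloxy)-4-(4-bromophenoxy)-2-(trimethylsilyl)phenyl trifluoromethanesulfonate F6. The conditions of step 6 with 12 would give 5,7-bis(benzyloxy)-2-[4-(benzyloxy)phenyl]-6-(4-bromophenoxy)-4H-chromen-4-one F7. Coupling of this bromide with propiolic acid under the conditions of step 7 at 50 °C would give 16.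

**Further compounds**

F1 | step 6 | 1-[2,4-bis(benzyloxy)-6-hydroxy-3-(4-iodophenoxy)phenyl]ethanone | CC(=O)c1c(O)cc(OCc2ccccc2)c(Oc2ccc(I)cc2)c1OCc1ccccc1
F2 | step 6 | 2-acetyl-3,5-bis(benzyloxy)-4-(4-iodophenoxy)phenyl 4-(benzyloxy)benzoate | CC(=O)c1c(OC(=O)c2ccc(OCc3ccccc3)cc2)cc(OCc2ccccc2)c(Oc2ccc(I)cc2)c1OCc1ccccc1
F3 | step 6 | 1-[2,4-bis(benzyloxy)-6-hydroxy-3-(4-iodophenoxy)phenyl]-3-[4-(benzyloxy)phenyl]propane-1,3-dione | O=C(CC(=O)c1c(O)cc(OCc2ccccc2)c(Oc2ccc(I)cc2)c1OCc1ccccc1)c1ccc(OCc2ccccc2)cc1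
F4 | step 10 | 4-({5,7-bis(benzyloxy)-2-[4-(benzyloxy)phenyl]-4-oxo-4H-chromen-6-yl}oxy)benzaldehyde | O=Cc1ccc(Oc2c(OCc3ccccc3)cc3oc(-c4ccc(OCc5ccccc5)cc4)cc(=O)c3c2OCc2ccccc2)cc1
F5 | step 10 | (2E)-3-[4-({5,7-bis(benzyloxy)-2-[4-(benzyloxy)phenyl]-4-oxo-4H-chromen-6-yl}oxy)phenyl]-1-(2-hydroxy-4,6-dimethoxyphenyl)prop-2-en-1-one | COc1cc(O)c(C(=O)/C=C/c2ccc(Oc3c(OCc4ccccc4)cc4oc(-c5ccc(OCc6ccccc6)cc5)cc(=O)c4c3OCc3ccccc3)cc2)c(OC)c1
F6 | step 4 | 3,5-bis(benzyloxy)-4-(4-bromophenoxy)-2-(trimethylsilyl)phenyl trifluoromethanesulfonate | C[Si](C)(C)c1c(OS(=O)(=O)C(F)(F)F)cc(OCc2ccccc2)c(Oc2ccc(Br)cc2)c1OCc1ccccc1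
F7 | step 4 | 5,7-bis(benzyloxy)-2-[4-(benzyloxy)phenyl]-6-(4-bromophenoxy)-4H-chromen-4-one | O=c1cc(-c2ccc(OCc3ccccc3)cc2)oc2cc(OCc3ccccc3)c(Oc3ccc(Br)cc3)c(OCc3ccccc3)c12
A1 | direct plan | 3,5-bis(benzyloxy)-4-hydroxybenzaldehyde | O=Cc1cc(OCc2ccccc2)c(O)c(OCc2ccccc2)c1
A2 | direct plan | 4-{3-acetyl-2,6-bis(benzyloxy)-4-[4-(benzyloxy)benzoyloxy]phenoxy}benzoic acid | OC(=O)c1ccc(Oc2c(OCc3ccccc3)cc(OC(=O)c3ccc(OCc4ccccc4)cc3)c(C(C)=O)c2OCc2ccccc2)cc1
A3 | direct plan | 1-[2-(benzyloxy)-6-hydroxy-4-methoxyphenyl]ethanone | CC(=O)c1c(OCc2ccccc2)cc(OC)cc1O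
A4 | direct plan | 2-acetyl-3-(benzyloxy)-5-methoxyphenyl 4-{3-acetyl-2,6-bis(benzyloxy)-4-[4-(benzyloxy)benzoyloxy]phenoxy}benzoate | CC(=O)c1c(OCc2ccccc2)cc(OC)cc1OC(=O)c1ccc(Oc2c(OCc3ccccc3)cc(OC(=O)c3ccc(OCc4ccccc4)cc3)c(C(C)=O)c2OCc2ccccc2)cc1
A5 | direct plan | 5-(benzyloxy)-2-[4-({5,7-bis(benzyloxy)-2-[4-(benzyloxy)phenyl]-4-oxo-4H-chromen-6-yl}oxy)phenyl]-7-methoxy-4H-chromen-4-one | COc1cc(OCc2ccccc2)c2c(=O)cc(-c3ccc(Oc4c(OCc5ccccc5)cc5oc(-c6ccc(OCc7ccccc7)cc6)cc(=O)c5c4OCc4ccccc4)cc3)oc2c1
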